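**Retrosynthetic overview**

1. Numbering and feature: C7/C8/C9 are the benzylic CH, ring-fusion CH and OCH2 of the free-phenol guaiacyl half, C7'/C8'/C9' those of the prenyloxyaryl half; ring A = C7–O–C9'–C8'–C8 (aryl endo), ring B = C7'–O–C9–C8–C8' (aryl exo). The route rests on the C9–C8–C8'–C9' chain shared by both rings: four carbons oxygenated at each end, i.e. a butenolide, whose C8 and C8' can take up the two different benzylic carbons C7 and C7' in turn.
2. Endgame disconnections: phenol O–Si; prenyl ether back to an allyl ether (cross-metathesis); ring A at C7–H (hydride to the ring A oxocarbenium ion, aryl endo); ring B at C7'–O (benzylic cation, aryl exo); both CH2OH groups from reduction of a menthyloxy lactone.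
3. Key disconnection: C7–C8 and C7'–C8' in one flask from a lithiated 2-aryl-1,3-dithiane (C7, ketone level), (5R)-5-menthyloxyfuran-2(5H)-one (C9 acetal, C9' carbonyl) and O-allylvanillin (C7', alcohol level).
4. Ring order: the auxiliary lactone is reduced away, ring B closes first, ring A second; the absolute configuration at C8/C8' is relayed from (−)-menthol through the crystallised (5R) acetal.

Key step: step 6

Assumption: C7' of 14 and 15 is expected as an epimer mixture and is written without a descriptor because step 8 is stereoconvergent; keto alcohol 18 and hemiketal 19 are treated as ring–chain tautomers, either of which enters step 10.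

**Route**

Step 1
Reactants: 1 furfural
Product: 3 racemic 5-hydroxyfuran-2(5H)-one, via furfural endoperoxide 2 (not isolated)
Conditions: O2, methylene blue (cat.), hν (visible), MeOH, rt
Reagents that add atoms: oxygen, O=O
Why: Sensitised photooxygenation of a furan: singlet oxygen adds [4+2] across C2/C5 to give endoperoxide 2, and methanol-assisted fragmentation expels the formyl carbon as methyl formate to leave the hydroxybutenolide, which may be racemic because its C5 centre is reset in step 2.

Step 2
Reactants: 3 racemic 5-hydroxyfuran-2(5H)-one; 4 (−)-menthol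
Product: 6 (5R)-5-[(1R,2S,5R)-menthyloxy]furan-2(5H)-one, via C5-epimeric menthyl acetal mixture 5 (not isolated)
Conditions: camphorsulfonic acid (cat.), toluene, reflux, Dean–Stark; crystallisation from petroleum ether, mother liquor re-equilibrated with the acid and recrystallised
Reagents that add atoms: none
Why: Acid-catalysed acetalisation of the pseudo-acid gives both C5 epimers 5, which interconvert through the ring oxocarbenium ion while the less soluble (5R) epimer is expected to crystallise, so crystallisation-driven epimerisation (second-order asymmetric transformation, menthol as the only chiral source) should funnel the material into 6.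

Step 3
Reactants: 7 vanillin; 8 propane-1,3-dithiol
Product: 9 4-(1,3-dithian-2-yl)-2-methoxyphenol
Conditions: BF3·OEt2 (cat.), CH2Cl2, 0 °C → rt
Reagents that add atoms: none
Why: Lewis-acid-catalysed dithioacetalisation of an aromatic aldehyde, which tolerates the free phenol and places C7 at the masked-ketone (acyl anion) oxidation level.

Step 4
Reactants: 9 4-(1,3-dithian-2-yl)-2-methoxyphenol
Product: 10 2-[3-methoxy-4-(triisopropylsilyloxy)phenyl]-1,3-dithiane
Conditions: iPr3SiCl, imidazole, DMF, rt
Reagents that add atoms: triisopropylsilyl chloride, CC(C)[Si](Cl)(C(C)C)C(C)C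
Why: Standard silylation of a phenol (silyl chloride–imidazole); the bulky silyl ether should survive n-BuLi, LiAlH4 and the Brønsted and Lewis acid steps and is removed last by fluoride without touching the prenyl ether.

Step 5
Reactants: 7 vanillin
Product: 11 4-allyloxy-3-methoxybenzaldehyde (O-allylvanillin)
Conditions: allyl bromide, K2CO3, acetone, reflux
Reagents that add atoms: allyl bromide, C=CCBr
Why: Williamson etherification of the phenol; the allyl ether stands in for the acid-labile prenyl ether through the acidic steps 8 and 10 and is converted into it in step 11.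

Step 6
Reactants: 10 2-[3-methoxy-4-(triisopropylsilyloxy)phenyl]-1,3-dithiane; 6 (5R)-5-[(1R,2S,5R)-menthyloxy]furan-2(5H)-one; 11 4-allyloxy-3-methoxybenzaldehyde
Product: 14 trans,trans aldol lactone (3S,4R,5R; C7' epimers), via 2-lithio-1,3-dithiane 12 (not isolated), via lithium lactone enolate 13 (not isolated)
Conditions: n-BuLi, THF, −78 °C; then 6, −78 °C; then 11, −78 °C; aq. NH4Cl, −78 °C
Reagents that add atoms: none
Why: n-BuLi deprotonates C7 of 10 to the aryl- and sulfur-stabilised carbanion 12, which adds in Michael fashion to the β-carbon of 6 (future C8) to give lithium enolate 13, and 13 adds to the aldehyde carbon of 11 (future C7') in an aldol reaction, so that C7–C8 and C7'–C8' form in one flask. The closest known reaction type is the tandem conjugate addition–aldol coupling of lithiated aryl dithioacetals with 5-alkoxyfuran-2(5H)-ones and aromatic aldehydes. No ring is closed here, but all eighteen skeletal carbons are assembled with C7 at the ketone level and C7' at the alcohol level. C8 is set by the (5R) acetal carbon C9, whose menthyloxy group blocks one face of the flat butenolide so that the carbanion enters anti to it; C8' is set by the new bulky dithianyl group on C8, the aldehyde approaching anti to it to give the trans,trans lactone; C7' is not controlled and need not be, since both carbinol epimers ionise to the same cation in step 8. The step needs 1,4- over 1,2-regioselectivity, secured by the soft delocalised dithiane anion and the unhindered doubly activated β-carbon, and π-facial selectivity, secured by the menthyloxy-bearing centre next to the reacting carbon. The trans C8/C8' relation becomes the cis ring fusion once C9' and C7' exchange roles between the lactone and ring B.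

Step 7
Reactants: 14 trans,trans aldol lactone
Product: 15 dithianyl triol (2R,3R; C7' epimers)
Conditions: LiAlH4, THF, 0 °C → rt; then H2O
Reagents that add atoms: none
Why: LiAlH4 reduction of a γ-alkoxy-γ-lactone: hydride opens the lactone at C9', the C9 hemiacetal alkoxide so released expels menthoxide to an aldehyde that is reduced in turn, so both C9 and C9' end as CH2OH while the dithiane, allyl ether, aryl silyl ether and the C8/C8' centres are untouched.

Step 8
Reactants: 15 dithianyl triol
Product: 17 ring B tetrahydrofuran (2S,3R,4R) bearing the dithiane, via C7' benzylic cation 16 (not isolated)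
Conditions: camphorsulfonic acid (cat.), CH2Cl2, 0 °C
Reagents that add atoms: none
Why: Stereoconvergent cationic cycloetherification: acid ionises the p-alkoxybenzylic C7' carbinol of either epimer to cation 16, the C9 hydroxyl captures it in a 5-exo closure (the C9' hydroxyl could only give an oxetane), and the reversible closure should settle the C7' aryl trans to the C8' hydroxymethyl group (7'S), the arrangement that is exo in the bicycle.

Step 9
Reactants: 17 ring B tetrahydrofuran bearing the dithiane
Product: 18 keto alcohol (3R,4R,5S)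
Conditions: MeI, CaCO3, MeCN–H2O, 45 °C
Reagents that add atoms: water, O
Why: Alkylative dithiane hydrolysis: S-methylation makes sulfur a leaving group, the aryl-stabilised thionium ion is trapped by water (or first by the C9' hydroxyl), and CaCO3 buffers the HI so that the allyl ether, silyl ether, benzylic ether and the C8 centre next to the new ketone should be preserved.

Step 10
Reactants: 18 keto alcohol
Product: 21 exo,endo furofuran allyl ether silyl ether (7R,7'S,8R,8'R), via ring A hemiketal 19 (not isolated), via ring A oxocarbenium ion 20 (not isolated)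
Conditions: Et3SiH, BF3·OEt2, CH2Cl2, −78 → −30 °C; cold aq. NaHCO3
Reagents that add atoms: none
Why: Ionic hydrogenation of a hemiketal (reductive etherification): BF3 converts the ring-closed tautomer 19 into the aryl-conjugated oxocarbenium ion 20 of the cis-fused 3,7-dioxabicyclo[3.3.0]octane and Et3SiH delivers hydride to C7 from the convex face, so the new C7–H is exo and the aryl endo, i.e. (7R), while the low temperature keeps the benzylic C–O bonds from re-ionising.

Step 11
Reactants: 21 exo,endo furofuran allyl ether silyl ether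
Product: 22 exo,endo furofuran prenyl ether silyl ether
Conditions: 2-methylbut-2-ene (excess), second-generation Grubbs catalyst RuCl2(=CHPh)(PCy3)(H2IMes) (cat.), CH2Cl2, 40 °C
Reagents that add atoms: 2-methylbut-2-ene, CC=C(C)C
Why: Olefin cross-metathesis of a terminal allyl ether with excess 2-methylbut-2-ene, which swaps the =CH2 terminus for an isopropylidene group with loss of propene and involves no stereocentre.

Step 12
Reactants: 22 exo,endo furofuran prenyl ether silyl ether
Product: 23 target CNP0185952.5
Conditions: Bu4NF, AcOH, THF, 0 °C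
Reagents that add atoms: none
Why: Fluoride-mediated cleavage of the aryl O–Si bond, driven by Si–F bond formation and buffered with acetic acid so that the phenoxide is protonated at once and the prenyl ether and benzylic ether centres are left alone.

**Compound list**

1 | furfural (furan-2-carbaldehyde) | O=Cc1ccco1 | starting material
2 | furfural endoperoxide, 2,3,7-trioxabicyclo[2.2.1]hept-5-ene-1-carbaldehyde (formed in the flask) | O=CC12C=CC(OO1)O2 | intermediate
3 | 5-hydroxyfuran-2(5H)-one, racemic | O=C1C=CC(O)O1 | intermediate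
4 | (−)-menthol, (1R,2S,5R)-2-isopropyl-5-methylcyclohexanol | C[C@@H]1CC[C@H]([C@@H](C1)O)C(C)C | starting material
5 | 5-[(1R,2S,5R)-menthyloxy]furan-2(5H)-one as the mixture of C5 epimers (formed in the flask) | O=C1C=CC(O[C@@H]2C[C@H](C)CC[C@H]2C(C)C)O1 | intermediate
6 | (5R)-5-[(1R,2S,5R)-menthyloxy]furan-2(5H)-one | O=C1C=C[C@H](O[C@@H]2C[C@H](C)CC[C@H]2C(C)C)O1 | intermediate
7 | vanillin | COc1cc(C=O)ccc1O | starting material
8 | propane-1,3-dithiol | SCCCS | starting material
9 | 4-(1,3-dithian-2-yl)-2-methoxyphenol | COc1cc(C2SCCCS2)ccc1O | intermediate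
10 | 2-[3-methoxy-4-(triisopropylsilyloxy)phenyl]-1,3-dithiane | COc1cc(C2SCCCS2)ccc1O[Si](C(C)C)(C(C)C)C(C)C | intermediate
11 | 4-allyloxy-3-methoxybenzaldehyde (O-allylvanillin) | COc1cc(C=O)ccc1OCC=C | intermediate
12 | 2-lithio-2-[3-methoxy-4-(triisopropylsilyloxy)phenyl]-1,3-dithiane (formed in the flask) | COc1cc(C2([Li])SCCCS2)ccc1O[Si](C(C)C)(C(C)C)C(C)C | intermediate
13 | lithium enolate of (4R,5R)-4-{2-[3-methoxy-4-(triisopropylsilyloxy)phenyl]-1,3-dithian-2-yl}-5-[(1R,2S,5R)-menthyloxy]dihydrofuran-2(3H)-one (formed in the flask) | [Li]OC1O[C@@H](O[C@@H]2C[C@H](C)CC[C@H]2C(C)C)[C@H](C2(SCCCS2)c2ccc(O[Si](C(C)C)(C(C)C)C(C)C)c(OC)c2)C=1 | intermediate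
14 | (3S,4R,5R)-3-[(4-allyloxy-3-methoxyphenyl)(hydroxy)methyl]-4-{2-[3-methoxy-4-(triisopropylsilyloxy)phenyl]-1,3-dithian-2-yl}-5-[(1R,2S,5R)-menthyloxy]dihydrofuran-2(3H)-one, both C7' epimers | O=C1O[C@@H](O[C@@H]2C[C@H](C)CC[C@H]2C(C)C)[C@H](C2(SCCCS2)c2ccc(O[Si](C(C)C)(C(C)C)C(C)C)c(OC)c2)[C@H]1C(O)c1ccc(OCC=C)c(OC)c1 | intermediate
15 | (2R,3R)-2-{2-[3-methoxy-4-(triisopropylsilyloxy)phenyl]-1,3-dithian-2-yl}-3-[(4-allyloxy-3-methoxyphenyl)(hydroxy)methyl]butane-1,4-diol, both C7' epimers | OC[C@H](C1(SCCCS1)c1ccc(O[Si](C(C)C)(C(C)C)C(C)C)c(OC)c1)[C@H](CO)C(O)c1ccc(OCC=C)c(OC)c1 | intermediate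
16 | C7' p-alkoxybenzylic cation derived from 15 (formed in the flask) | OC[C@H](C1(SCCCS1)c1ccc(O[Si](C(C)C)(C(C)C)C(C)C)c(OC)c1)[C@H](CO)[CH+]c1ccc(OCC=C)c(OC)c1 | intermediate
17 | [(2S,3R,4R)-2-(4-allyloxy-3-methoxyphenyl)-4-{2-[3-methoxy-4-(triisopropylsilyloxy)phenyl]-1,3-dithian-2-yl}oxolan-3-yl]methanol | OC[C@@H]1[C@@H](c2ccc(OCC=C)c(OC)c2)OC[C@@H]1C1(SCCCS1)c1ccc(O[Si](C(C)C)(C(C)C)C(C)C)c(OC)c1 | intermediate
18 | [(3R,4R,5S)-5-(4-allyloxy-3-methoxyphenyl)-4-(hydroxymethyl)oxolan-3-yl][3-methoxy-4-(triisopropylsilyloxy)phenyl]methanone | OC[C@@H]1[C@@H](c2ccc(OCC=C)c(OC)c2)OC[C@@H]1C(=O)c1ccc(O[Si](C(C)C)(C(C)C)C(C)C)c(OC)c1 | intermediate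
19 | ring A hemiketal, (3aR,4S,6aR)-4-(4-allyloxy-3-methoxyphenyl)-1-[3-methoxy-4-(triisopropylsilyloxy)phenyl]tetrahydro-1H,3H-furo[3,4-c]furan-1-ol, C7 anomers (formed in the flask) | COc1cc(C2(O)OC[C@H]3[C@@H]2CO[C@@H]3c2ccc(OCC=C)c(OC)c2)ccc1O[Si](C(C)C)(C(C)C)C(C)C | intermediate
20 | ring A oxocarbenium ion derived from 19 (formed in the flask) | COc1cc(C2=[O+]C[C@H]3[C@@H]2CO[C@@H]3c2ccc(OCC=C)c(OC)c2)ccc1O[Si](C(C)C)(C(C)C)C(C)C | intermediate
21 | (1R,3aR,4S,6aR)-4-(4-allyloxy-3-methoxyphenyl)-1-[3-methoxy-4-(triisopropylsilyloxy)phenyl]tetrahydro-1H,3H-furo[3,4-c]furan | COc1cc([C@@H]2OC[C@H]3[C@@H]2CO[C@@H]3c2ccc(OCC=C)c(OC)c2)ccc1O[Si](C(C)C)(C(C)C)C(C)C | intermediate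
22 | (1R,3aR,4S,6aR)-1-[3-methoxy-4-(triisopropylsilyloxy)phenyl]-4-[3-methoxy-4-(3-methylbut-2-enyloxy)phenyl]tetrahydro-1H,3H-furo[3,4-c]furan | COc1cc([C@@H]2OC[C@H]3[C@@H]2CO[C@@H]3c2ccc(OCC=C(C)C)c(OC)c2)ccc1O[Si](C(C)C)(C(C)C)C(C)C | intermediate
23 | 2-methoxy-4-{(1R,3aR,4S,6aR)-4-[3-methoxy-4-(3-methylbut-2-enyloxy)phenyl]tetrahydro-1H,3H-furo[3,4-c]furan-1-yl}phenol (7R,7'S,8R,8'R), CNP0185952.5 | COc1cc([C@@H]2OC[C@H]3[C@@H]2CO[C@@H]3c2ccc(OCC=C(C)C)c(OC)c2)ccc1O | target

**Step count and risks**

Total steps: 12. Longest linear sequence: 9 steps (1, 2, 6–12; the vanillin branch 3, 4, 6–12 is equally long).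

Steps most likely to fail:

1. Step 6. The hindered lithium enolate 13 may be captured only slowly by the aldehyde, so that proton transfer, loss of the dithiane anion by retro-Michael reaction or retro-aldol cleavage on warming competes, and facial control at C8' may erode. Fallback: the three-component coupling is divided into two operations. Setting out from 10 and 6, only the conjugate addition is run and the enolate is protonated at −78 °C to isolate (4R,5R)-4-{2-[3-methoxy-4-(triisopropylsilyloxy)phenyl]-1,3-dithian-2-yl}-5-[(1R,2S,5R)-menthyloxy]dihydrofuran-2(3H)-one F1. Its enolate is then regenerated with LiN(iPr)2 in THF at −78 °C, lithium is exchanged for zinc with ZnCl2, and 11 is added; the zinc aldolate is less prone to retro-aldol cleavage and the aldehyde should again enter anti to the C8 substituent. The fallback returns to the route at 14.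

2. Step 10. BF3 may re-ionise the benzylic C7–O or C7'–O bonds and equilibrate the kinetically formed endo aryl toward the exo,exo isomer, hydride may attack the oxocarbenium ion with too little facial preference, or the open ketone tautomer may be reduced directly. Fallback: ring A is closed by C9'–O bond formation instead of C7–H formation, so that no cation arises at C7. Setting out from 18, NaBH4 in MeOH at 0 °C gives the C7 carbinols. The (7R) diol, (R)-[(3R,4R,5S)-5-(4-allyloxy-3-methoxyphenyl)-4-(hydroxymethyl)oxolan-3-yl][3-methoxy-4-(triisopropylsilyloxy)phenyl]methanol F2, is separated from its (7S) epimer F3, which MnO2 in CH2Cl2 oxidises back to 18 for recycling. The primary C9' hydroxyl of F2 is sulfonylated selectively (TsCl, pyridine, 0 °C) to the mono-tosylate F4, and NaH in THF closes ring A by intramolecular Williamson etherification with retention at C7. The fallback returns to the route at 21.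

3. Step 8. The C7' cation may be captured irreversibly by the electron-rich aryl ring on C7 (Friedel–Crafts closure to an aryltetralin) or be held up by the dithiane sulfur instead of being taken by the C9 hydroxyl. Fallback: the order of unmasking is changed. Setting out from 15, the MeI/CaCO3 hydrolysis (MeCN–H2O, 45 °C) is run first to give (2R,3R)-3-[(4-allyloxy-3-methoxyphenyl)(hydroxy)methyl]-4-hydroxy-2-(hydroxymethyl)-1-[3-methoxy-4-(triisopropylsilyloxy)phenyl]butan-1-one F5 (in equilibrium with its ring A hemiketal). In F5 the C7 aryl ring is deactivated as an aryl ketone and no sulfur remains; catalytic camphorsulfonic acid in CH2Cl2 at 0 °C then closes ring B. The fallback returns to the route at 18.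

**Further compounds**

F1 | step 6 | (4R,5R)-4-{2-[3-methoxy-4-(triisopropylsilyloxy)phenyl]-1,3-dithian-2-yl}-5-[(1R,2S,5R)-menthyloxy]dihydrofuran-2(3H)-one | O=C1O[C@@H](O[C@@H]2C[C@H](C)CC[C@H]2C(C)C)[C@H](C2(SCCCS2)c2ccc(O[Si](C(C)C)(C(C)C)C(C)C)c(OC)c2)C1
F2 | step 10 | (R)-[(3R,4R,5S)-5-(4-allyloxy-3-methoxyphenyl)-4-(hydroxymethyl)oxolan-3-yl][3-methoxy-4-(triisopropylsilyloxy)phenyl]methanol, the (7R) diol | OC[C@@H]1[C@@H](c2ccc(OCC=C)c(OC)c2)OC[C@@H]1[C@@H](O)c1ccc(O[Si](C(C)C)(C(C)C)C(C)C)c(OC)c1
F3 | step 10 | (S)-[(3R,4R,5S)-5-(4-allyloxy-3-methoxyphenyl)-4-(hydroxymethyl)oxolan-3-yl][3-methoxy-4-(triisopropylsilyloxy)phenyl]methanol, the (7S) diol | OC[C@@H]1[C@@H](c2ccc(OCC=C)c(OC)c2)OC[C@@H]1[C@H](O)c1ccc(O[Si](C(C)C)(C(C)C)C(C)C)c(OC)c1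
F4 | step 10 | primary C9' p-toluenesulfonate of F2 | Cc1ccc(cc1)S(=O)(=O)OC[C@@H]1[C@@H](c2ccc(OCC=C)c(OC)c2)OC[C@@H]1[C@@H](O)c1ccc(O[Si](C(C)C)(C(C)C)C(C)C)c(OC)c1
F5 | step 8 | (2R,3R)-3-[(4-allyloxy-3-methoxyphenyl)(hydroxy)methyl]-4-hydroxy-2-(hydroxymethyl)-1-[3-methoxy-4-(triisopropylsilyloxy)phenyl]butan-1-one, both C7' epimers | OC[C@H](C(=O)c1ccc(O[Si](C(C)C)(C(C)C)C(C)C)c(OC)c1)[C@H](CO)C(O)c1ccc(OCC=C)c(OC)c1
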